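**Strategy**

Plakortolide K (C1 lactone carbonyl, C3 peroxy CH, C4 carbinol carbon of the lactone, C6 peroxy quaternary carbon, C7–C18 chain) is cut back to a bridged peroxide. On the chair of ring A (the 1,2-dioxane) the C4 oxygen and C7 are cis and 1,3-diaxial, so they are joined through C8 as a temporary δ-lactone. The key step closes ring A by conjugate addition of a C3 hydroperoxy ketal to C6 of this unsaturated lactone; it forms the C6–O bond and fixes C6 relative to C4 in one operation. The precursor is an (R)-configured 4-methyl-5,6-dihydropyran-2-one whose quaternary carbinol carbon (future C4) carries the hydroperoxy methyl ketal of a tert-butyl β-keto ester.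

Key step: step 10

Remark: the atom numbers C1–C18 of the target are used for every intermediate; 20 and 21 arise as C3 ketal epimers of which one is drawn, since both ionise to the same cation in step 11; short-lived ions inside a mechanism are described in the Why lines, whereas species that persist until the next reagent is added are numbered.

**Route**

Step 1
Reactants: 1 1,10-dibromodecane; 2 phenylmagnesium bromide
Product: 3 (10-bromodecyl)benzene
Conditions: 1 (3 equiv), Li2CuCl4 (3 mol %), THF, −10 °C to rt; excess 1 recovered by distillation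
Reagents that add atoms: none
Why: Kochi copper-catalysed cross-coupling of an aryl Grignard reagent with a primary alkyl bromide, in which the excess of dibromide should suppress double arylation.

Step 2
Reactants: 3 (10-bromodecyl)benzene
Product: 4 (10-phenyldecyl)triphenylphosphonium bromide
Conditions: PPh3, MeCN, reflux
Reagents that add atoms: triphenylphosphine, c1ccccc1P(c1ccccc1)c1ccccc1
Why: SN2 quaternisation of the primary bromide by the phosphine should give the Wittig salt.

Step 3
Reactants: 5 (S)-lactic acid; 6 pivalaldehyde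
Product: 7 (2S,5S)-2-tert-butyl-5-methyl-1,3-dioxolan-4-one
Conditions: TsOH·H2O (cat.), H2SO4 (cat.), pentane, reflux, Dean–Stark; crystallisation from pentane/Et2O at −78 °C
Reagents that add atoms: none
Why: acid-catalysed acetalisation with azeotropic removal of water, in which the acetal carbon is set under thermodynamic control in favour of the cis isomer that crystallisation should purify.

Step 4
Reactants: 7 (2S,5S)-2-tert-butyl-5-methyl-1,3-dioxolan-4-one; 8 3-bromo-2-methylprop-1-ene
Product: 10 (2S,5R)-2-tert-butyl-5-methyl-5-(2-methylprop-2-en-1-yl)-1,3-dioxolan-4-one, via lithium enolate 9 (not isolated)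
Conditions: LiN(i-Pr)2, THF, −78 °C; then 8, −78 °C
Reagents that add atoms: none
Why: enolate alkylation under self-regeneration of stereocentres, in which the tert-butyl group on the acetal carbon shields one face of the planar enolate so that the allylic bromide enters trans to it and sets the quaternary carbon (future C4) with overall retention.

Step 5
Reactants: 10 (2S,5R)-2-tert-butyl-5-methyl-5-(2-methylprop-2-en-1-yl)-1,3-dioxolan-4-one
Product: 11 (2R)-2-hydroxy-2,4-dimethylpent-4-enoic acid
Conditions: LiOH, THF/H2O, 0 °C to rt; then 1 M HCl to pH 2 at 0 °C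
Reagents that add atoms: water (delivered as hydroxide), O
Why: saponification of the acylal-type ester followed by collapse of the hemiacetal to pivalaldehyde; the quaternary centre cannot epimerise and cold acidification avoids acid-catalysed lactonisation onto the 1,1-disubstituted alkene.

Step 6
Reactants: 11 (2R)-2-hydroxy-2,4-dimethylpent-4-enoic acid; 12 acryloyl chloride
Product: 14 (2R)-2,4-dimethyl-2-(prop-2-enoyloxy)pent-4-enoic acid, via bis-acryloyl mixed anhydride 13 (not isolated)
Conditions: 12 (2.5 equiv), Et3N, DMAP (cat.), CH2Cl2, 0 °C to rt; then H2O, THF, rt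
Reagents that add atoms: none
Why: DMAP-catalysed acylation should esterify the tertiary hydroxyl; the carboxyl group is acylated as well and that mixed anhydride is hydrolysed at its unhindered acryloyl carbonyl.

Step 7
Reactants: 14 (2R)-2,4-dimethyl-2-(prop-2-enoyloxy)pent-4-enoic acid
Product: 15 (2R)-2,4-dimethyl-6-oxo-3,6-dihydro-2H-pyran-2-carboxylic acid
Conditions: second-generation Grubbs catalyst (H2IMes)(PCy3)Cl2Ru=CHPh (5 mol %), toluene (0.01 M), 80 °C
Reagents that add atoms: none
Why: ring-closing metathesis between the acrylate and the 1,1-disubstituted alkene with loss of ethylene; the six-membered ring forces the cis geometry of the C6=C7 bond, which an intermolecular olefination of a methyl ketone would not guarantee, and the quaternary carbinol centre favours closure (Thorpe–Ingold effect).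

Step 8
Reactants: 15 (2R)-2,4-dimethyl-6-oxo-3,6-dihydro-2H-pyran-2-carboxylic acid; 16 mono-tert-butyl malonate
Product: 19 tert-butyl 3-[(2R)-2,4-dimethyl-6-oxo-3,6-dihydro-2H-pyran-2-yl]-3-oxopropanoate, via acyl imidazolide 17 (not isolated), via acylmalonic half ester 18 (not isolated)
Conditions: CDI, THF, rt; then 16, MgCl2, Et3N, THF, rt to 40 °C; aq. citric acid
Reagents that add atoms: none
Why: Masamune–Brooks homologation, in which the magnesium enolate of the malonate half ester is C-acylated by the imidazolide and then decarboxylates; because the C4 oxygen is already tied up in the lactone, no free γ-hydroxyl can close onto the β-keto ester to give a tetronic acid.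

Step 9
Reactants: 19 tert-butyl 3-[(2R)-2,4-dimethyl-6-oxo-3,6-dihydro-2H-pyran-2-yl]-3-oxopropanoate
Product: 20 tert-butyl (3R)-3-[(2R)-2,4-dimethyl-6-oxo-3,6-dihydro-2H-pyran-2-yl]-3-hydroperoxy-3-methoxypropanoate (3R drawn; 3S epimer also formed)
Conditions: urea·H2O2 (5 equiv), Sc(OTf)3 (10 mol %), MeOH, rt
Reagents that add atoms: hydrogen peroxide (as its urea adduct), OO; methanol, CO
Why: Lewis-acid-catalysed perhydrolysis and ketalisation of the ketone through its oxocarbenium ion, the established way from ketones to hydroperoxy methyl ketals; C3 forms unselectively, both epimers are carried on, and the tert-butyl ester cannot close to a peroxylactone.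

Step 10
Reactants: 20 tert-butyl (3R)-3-[(2R)-2,4-dimethyl-6-oxo-3,6-dihydro-2H-pyran-2-yl]-3-hydroperoxy-3-methoxypropanoate
Product: 21 tert-butyl 2-[(1R,4R,5R)-4-methoxy-1,5-dimethyl-7-oxo-2,3,6-trioxabicyclo[3.3.1]nonan-4-yl]acetate (bridged peroxy δ-lactone; ketal epimers)
Conditions: Et2NH (0.5 equiv), CF3CH2OH, 0 °C to rt
Reagents that add atoms: none
Why: Et2NH deprotonates the hydroperoxide reversibly, the peroxy anion adds to C6 (the β-carbon of the unsaturated δ-lactone), and CF3CH2OH protonates the resulting lactone enolate at C7 before it can attack the O–O bond and collapse to an epoxide. The closest known reaction type is the amine-mediated intramolecular oxa-Michael addition of hydroperoxy ketals to α,β-unsaturated esters and butenolides, which gives 3-alkoxy-1,2-dioxanes; here the acceptor bears a second β-substituent and is locked s-trans in a ring. Ring A closes in the 6-exo-trig mode through the new C6–O bond, and with the δ-lactone as the second three-atom bridge the product is a 2,3,6-trioxabicyclo[3.3.1]nonan-7-one. The new stereocentre C6 is controlled by the substrate: the peroxide hangs from C3 on C4, a member of the lactone ring, and can reach only the face of C6 on its own side, so the C4 oxygen and C7 end cis (1,3-diaxial) on ring A and no C6 epimer can form. The step needs conjugate addition to win over attack at the two ester carbonyls; the tert-butyl ester blocks peroxylactone formation at C1, and attack at the lactone carbonyl C8 is reversible and leads nowhere. Both C3 epimers of 20 should cyclise and they converge in step 11.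

Step 11
Reactants: 21 tert-butyl 2-[(1R,4R,5R)-4-methoxy-1,5-dimethyl-7-oxo-2,3,6-trioxabicyclo[3.3.1]nonan-4-yl]acetate
Product: 22 tert-butyl 2-[(1R,4R,5R)-1,5-dimethyl-7-oxo-2,3,6-trioxabicyclo[3.3.1]nonan-4-yl]acetate
Conditions: Et3SiH (5 equiv), TMSOTf (0.3 equiv), CH2Cl2, −78 to −40 °C
Reagents that add atoms: none
Why: ionic reduction of a ketal, in which loss of methoxide from either C3 epimer gives one peroxycarbenium ion and the silane delivers hydride axially from the exo face of ring A, away from the lactone bridge, so that C3–H ends anti to the C4 oxygen (3R of the target).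

Step 12
Reactants: 22 tert-butyl 2-[(1R,4R,5R)-1,5-dimethyl-7-oxo-2,3,6-trioxabicyclo[3.3.1]nonan-4-yl]acetate
Product: 23 tert-butyl 2-[(1R,4R,5R)-7-hydroxy-1,5-dimethyl-2,3,6-trioxabicyclo[3.3.1]nonan-4-yl]acetate (lactol; both C7 epimers)
Conditions: i-Bu2AlH (1.15 equiv), CH2Cl2, −78 °C; aq. potassium sodium tartrate
Reagents that add atoms: none
Why: partial reduction of a lactone to its lactol through a tetrahedral aluminate that persists at −78 °C; the hindered tert-butyl ester and the dialkyl peroxide should react more slowly than the δ-lactone, and the configuration of the lactol carbon does not matter.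

Step 13
Reactants: 23 tert-butyl 2-[(1R,4R,5R)-7-hydroxy-1,5-dimethyl-2,3,6-trioxabicyclo[3.3.1]nonan-4-yl]acetate; 4 (10-phenyldecyl)triphenylphosphonium bromide
Product: 25 tert-butyl 2-[(3R,4R,6S)-4-hydroxy-4,6-dimethyl-6-[(2Z)-12-phenyldodec-2-en-1-yl]-1,2-dioxan-3-yl]acetate, via phosphonium ylide 24 (not isolated)
Conditions: 4 (3.0 equiv), NaN(SiMe3)2 (2.9 equiv), THF, 0 °C; then 23, −78 to 0 °C; aq. NH4Cl
Reagents that add atoms: none
Why: Wittig olefination of a lactol through its open hydroxy aldehyde, one equivalent of ylide serving as base; the unstabilised ylide should give mainly the Z-alkene (erased in step 15), and the reaction opens the bridge, attaches C9–C18 with the phenyl group and frees the C4 hydroxyl.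

Step 14
Reactants: 25 tert-butyl 2-[(3R,4R,6S)-4-hydroxy-4,6-dimethyl-6-[(2Z)-12-phenyldodec-2-en-1-yl]-1,2-dioxan-3-yl]acetate
Product: 27 (3R,4R,6S)-8,9-didehydroplakortolide K with a (Z)-C8=C9 bond, via hydroxy acid 26 (not isolated)
Conditions: CF3CO2H/CH2Cl2 (1:4), 0 °C to rt
Reagents that add atoms: none
Why: acidolysis of the tert-butyl ester with loss of isobutene, then 5-exo-trig lactonisation of the C4 hydroxyl onto C1, which is easy because C2 and the C4 oxygen are cis on ring A; dialkyl peroxides tolerate CF3CO2H, no stereocentre is touched, and any material already lactonised in step 13 converges here.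

Step 15
Reactants: 27 (3R,4R,6S)-8,9-didehydroplakortolide K
Product: 28 plakortolide K
Conditions: KO2CN=NCO2K, AcOH, MeOH/CH2Cl2, 0 °C to rt
Reagents that add atoms: none
Why: diimide reduction, in which diimide formed in the flask transfers two hydrogens to the unpolarised disubstituted alkene in a concerted syn fashion and leaves untouched the O–O bond that catalytic hydrogenation would cleave.

**Compound list**

1 | 1,10-dibromodecane | BrCCCCCCCCCCBr | starting material
2 | phenylmagnesium bromide | Br[Mg]c1ccccc1 | starting material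
3 | (10-bromodecyl)benzene | BrCCCCCCCCCCc1ccccc1 | intermediate
4 | (10-phenyldecyl)triphenylphosphonium bromide | [Br-].c1ccccc1CCCCCCCCCC[P+](c1ccccc1)(c1ccccc1)c1ccccc1 | intermediate
5 | (S)-lactic acid | C[C@H](O)C(=O)O | starting material
6 | pivalaldehyde (2,2-dimethylpropanal) | CC(C)(C)C=O | starting material
7 | (2S,5S)-2-tert-butyl-5-methyl-1,3-dioxolan-4-one (cis) | C[C@@H]1O[C@H](C(C)(C)C)OC1=O | intermediate
8 | 3-bromo-2-methylprop-1-ene | CC(=C)CBr | starting material
9 | lithium enolate of 7 (2S) | [Li+].CC1=C([O-])O[C@@H](C(C)(C)C)O1 | intermediate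
10 | (2S,5R)-2-tert-butyl-5-methyl-5-(2-methylprop-2-en-1-yl)-1,3-dioxolan-4-one | C[C@]1(CC(C)=C)O[C@H](C(C)(C)C)OC1=O | intermediate
11 | (2R)-2-hydroxy-2,4-dimethylpent-4-enoic acid | C[C@@](O)(CC(C)=C)C(=O)O | intermediate
12 | acryloyl chloride | C=CC(=O)Cl | starting material
13 | acrylic (2R)-2,4-dimethyl-2-(prop-2-enoyloxy)pent-4-enoic anhydride | C=CC(=O)O[C@](C)(CC(C)=C)C(=O)OC(=O)C=C | intermediate
14 | (2R)-2,4-dimethyl-2-(prop-2-enoyloxy)pent-4-enoic acid | C=CC(=O)O[C@](C)(CC(C)=C)C(=O)O | intermediate
15 | (2R)-2,4-dimethyl-6-oxo-3,6-dihydro-2H-pyran-2-carboxylic acid | CC1=CC(=O)O[C@](C)(C1)C(=O)O | intermediate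
16 | mono-tert-butyl malonate | CC(C)(C)OC(=O)CC(=O)O | starting material
17 | (2R)-2-(imidazol-1-ylcarbonyl)-2,4-dimethyl-2,3-dihydropyran-6-one (acyl imidazolide of 15) | CC1=CC(=O)O[C@](C)(C1)C(=O)n1ccnc1 | intermediate
18 | 2-(tert-butoxycarbonyl)-3-[(2R)-2,4-dimethyl-6-oxo-3,6-dihydro-2H-pyran-2-yl]-3-oxopropanoic acid | CC1=CC(=O)O[C@](C)(C1)C(=O)C(C(=O)O)C(=O)OC(C)(C)C | intermediate
19 | tert-butyl 3-[(2R)-2,4-dimethyl-6-oxo-3,6-dihydro-2H-pyran-2-yl]-3-oxopropanoate | CC1=CC(=O)O[C@](C)(C1)C(=O)CC(=O)OC(C)(C)C | intermediate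
20 | tert-butyl (3R)-3-[(2R)-2,4-dimethyl-6-oxo-3,6-dihydro-2H-pyran-2-yl]-3-hydroperoxy-3-methoxypropanoate (3S epimer also formed) | CC1=CC(=O)O[C@](C)(C1)[C@](OC)(OO)CC(=O)OC(C)(C)C | intermediate
21 | tert-butyl 2-[(1R,4R,5R)-4-methoxy-1,5-dimethyl-7-oxo-2,3,6-trioxabicyclo[3.3.1]nonan-4-yl]acetate (4-epimer also formed) | C[C@]1(CC(=O)O3)C[C@]3(C)[C@@](OC)(CC(=O)OC(C)(C)C)OO1 | intermediate
22 | tert-butyl 2-[(1R,4R,5R)-1,5-dimethyl-7-oxo-2,3,6-trioxabicyclo[3.3.1]nonan-4-yl]acetate | C[C@]1(CC(=O)O3)C[C@]3(C)[C@@H](CC(=O)OC(C)(C)C)OO1 | intermediate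
23 | tert-butyl 2-[(1R,4R,5R)-7-hydroxy-1,5-dimethyl-2,3,6-trioxabicyclo[3.3.1]nonan-4-yl]acetate (both lactol epimers) | C[C@]1(CC(O)O3)C[C@]3(C)[C@@H](CC(=O)OC(C)(C)C)OO1 | intermediate
24 | (10-phenyldecylidene)triphenylphosphorane | c1ccccc1CCCCCCCCCC=P(c1ccccc1)(c1ccccc1)c1ccccc1 | intermediate
25 | tert-butyl 2-[(3R,4R,6S)-4-hydroxy-4,6-dimethyl-6-[(2Z)-12-phenyldodec-2-en-1-yl]-1,2-dioxan-3-yl]acetate | C[C@]1(C/C=C\CCCCCCCCCc2ccccc2)C[C@@](C)(O)[C@@H](CC(=O)OC(C)(C)C)OO1 | intermediate
26 | 2-[(3R,4R,6S)-4-hydroxy-4,6-dimethyl-6-[(2Z)-12-phenyldodec-2-en-1-yl]-1,2-dioxan-3-yl]acetic acid | C[C@]1(C/C=C\CCCCCCCCCc2ccccc2)C[C@@](C)(O)[C@@H](CC(=O)O)OO1 | intermediate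
27 | (3R,4R,6S)-8,9-didehydroplakortolide K: ring A (4,6-dimethyl-1,2-dioxane) cis-fused at C3–C4 to ring B (γ-lactone O–C4, C1=O, C2H2, C3), C6 bearing (2Z)-12-phenyldodec-2-enyl | C[C@]1(C/C=C\CCCCCCCCCc2ccccc2)C[C@@]2(C)OC(=O)C[C@H]2OO1 | intermediate
28 | plakortolide K, (3R,4R,6S): the same bicycle with C6 bearing methyl and 12-phenyldodecyl | C[C@]1(CCCCCCCCCCCCc2ccccc2)C[C@@]2(C)OC(=O)C[C@H]2OO1 | target

**Step count and risk**

Total: 15 steps. Longest linear sequence: 13 steps (steps 3–15, from (S)-lactic acid); steps 1–2 are a two-step branch that joins at step 13.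

The three steps most likely to fail:

Step 10. The peroxy anion is itself a good leaving group, so the addition to the hindered, β,β-disubstituted acceptor may be slow and may run backwards, or the transient enolate may attack the O–O bond and collapse to an epoxide. The fallback sets out from 20 and replaces nucleophilic by electrophilic activation of the C6=C7 bond. Treatment with Hg(OAc)2 and catalytic HClO4 in CH2Cl2 should bring about cycloperoxymercuration, which on α,β-unsaturated esters places the peroxide on the β-carbon and mercury on the α-carbon. The tether again reaches only one face of C6, and anti addition would give tert-butyl 2-[(1R,4R,5R,8S)-8-(acetoxymercurio)-4-methoxy-1,5-dimethyl-7-oxo-2,3,6-trioxabicyclo[3.3.1]nonan-4-yl]acetate F1. Reductive demercuration with NaBH4 in aqueous NaOH at 0 °C would replace C7–Hg by C7–H and come back to the route at 21.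

Step 13. The bridged lactolate may open slowly, which leaves the aldehyde exposed to excess ylide and alkoxide at 0 °C. Deprotonation at C7 with β-elimination of the C6 peroxide, or Kornblum–DeLaMare-type attack of base at C3–H, could then outrun olefination. The fallback sets out from 23 and forms ring B before the olefination, so that a free aldehyde meets one equivalent of ylide at low temperature only. NaBH4 in MeOH at 0 °C would give tert-butyl 2-[(3R,4R,6S)-4-hydroxy-6-(2-hydroxyethyl)-4,6-dimethyl-1,2-dioxan-3-yl]acetate F2. CF3CO2H/CH2Cl2 (then aq. NaHCO3/MeOH to cleave any trifluoroacetate) would close ring B to the (3R,4R,6S)-6-(2-hydroxyethyl) analogue of 28, F3. Dess–Martin periodinane with NaHCO3 in CH2Cl2 would give the (3R,4R,6R)-6-(2-oxoethyl) analogue of 28, F4 (same spatial arrangement; the C6 descriptor changes by priority only). Adding F4 to 1.05 equiv of ylide 24 in THF at −78 °C, where carbonyl addition should be much faster than deprotonation, would come back to the route at 27.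

Step 9. The C3 carbonyl is hindered by the quaternary C4 and belongs to a chelating, enolisable β-keto ester, so perhydrolysis may stall at the ketone, or the Lewis acid may instead open the lactone by methanolysis.

**Further compounds**

F1 | step 10 | tert-butyl 2-[(1R,4R,5R,8S)-8-(acetoxymercurio)-4-methoxy-1,5-dimethyl-7-oxo-2,3,6-trioxabicyclo[3.3.1]nonan-4-yl]acetate | C[C@]1([C@H]([Hg]OC(C)=O)C(=O)O3)C[C@]3(C)[C@@](OC)(CC(=O)OC(C)(C)C)OO1
F2 | step 13 | tert-butyl 2-[(3R,4R,6S)-4-hydroxy-6-(2-hydroxyethyl)-4,6-dimethyl-1,2-dioxan-3-yl]acetate | C[C@]1(CCO)C[C@@](C)(O)[C@@H](CC(=O)OC(C)(C)C)OO1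
F3 | step 13 | (3R,4R,6S)-6-(2-hydroxyethyl) analogue of 28 (ring A/ring B bicycle, C6 bearing methyl and CH2CH2OH) | C[C@]1(CCO)C[C@@]2(C)OC(=O)C[C@H]2OO1
F4 | step 13 | (3R,4R,6R)-6-(2-oxoethyl) analogue of 28 (ring A/ring B bicycle, C6 bearing methyl and CH2CHO) | C[C@]1(CC=O)C[C@@]2(C)OC(=O)C[C@H]2OO1
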